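Both prenyl chains, at C8 of ring A and C5' of ring B, end in the same trisubstituted C2''=C3'' olefin, so each is cut at that double bond back to a plain allyl group. A single twofold ruthenium-catalysed cross-metathesis with 2-methylbut-2-ene then turns an 8,5'-diallyl flavone tetraacetate into the diprenyl tetraacetate, forming both olefins at once and leaving the flavone core untouched. The diallyl precursor is reached from rutin: its 3-O-sugar steers allylation to O7 and O4', the freed O3 is methylated, and an acetylative double Claisen rearrangement carries the allyl groups to C8 and C5' while installing all four acetates. Methanolysis releases the target.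

Key step: step 5

Remark on the chemistry: the target has no stereocentre and each side-chain olefin carries two identical methyl groups, so there is no enantiomer or E/Z isomer to control; it is made as the achiral compound.
Assumption: rutin (quercetin 3-O-rutinoside) serves as the commercial source of the quercetin skeleton, because its sugar masks O3 while O7 and O4' are allylated; O5 and O3' are acetylated before the allyl shifts so that the 5-OH/C4=O chelate, which would favour C6, is absent.

Step 1
Reactants: 1 rutin (quercetin 3-O-[α-L-rhamnopyranosyl-(1→6)-β-D-glucopyranoside]); 2 allyl bromide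
Product: 3 7,4'-di-O-allylrutin
Conditions: allyl bromide (2.2 equiv), K2CO3 (2.5 equiv), DMF, rt → 40 °C, N2
Reagents that add atoms: allyl bromide, C=CCBr
Why: Williamson etherification should take place at the two most acidic phenols, 7-OH and 4'-OH, because O3 is glycosylated, 5-OH is chelated to C4=O and 3'-OH is the weakest acid, the same site preference as in the familiar 7,4'-dibenzylation of rutin.

Step 2
Reactants: 3 7,4'-di-O-allylrutin
Product: 4 7,4'-di-O-allylquercetin
Conditions: 2 M aq. HCl, EtOH, 80 °C
Reagents that add atoms: none
Why: Acid-catalysed glycoside hydrolysis should cleave the enol-type 3-O-acetal linkage and release the sugars, while aryl allyl ethers are inert to hot dilute aqueous acid.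

Step 3
Reactants: 4 7,4'-di-O-allylquercetin; 5 iodomethane
Product: 6 7,4'-di-O-allyl-3-O-methylquercetin
Conditions: MeI (1.1 equiv), K2CO3 (1.2 equiv), DMF, 0 °C → rt
Reagents that add atoms: iodomethane, CI
Why: Williamson O-methylation with one equivalent of electrophile should select the enolic 3-OH, the most acidic hydroxyl left, over the chelated 5-OH and the weakly acidic 3'-OH.

Step 4
Reactants: 6 7,4'-di-O-allyl-3-O-methylquercetin
Product: 9 8,5'-diallyl-3-O-methylquercetin 5,7,3',4'-tetraacetate, via 5,3'-di-O-acetyl-7,4'-di-O-allyl-3-O-methylquercetin 7 (not isolated), via 5,3'-di-O-acetyl-8,5'-diallyl-3-O-methylquercetin 8 (not isolated)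
Conditions: Ac2O (excess), NaOAc, PhNEt2, 120 °C; then 200 °C (sealed tube), Ar
Reagents that add atoms: acetic anhydride, CC(=O)OC(C)=O
Why: Acetylation followed by two aromatic Claisen [3,3] rearrangements with acetylative trapping should send the O4' allyl group to C5' (C3' is substituted) and the O7 allyl group to C8 (favoured by C7=C8 bond fixation in the benzopyranone once the 5-OH chelate is capped), the new phenols being acetylated as formed so that they neither oxidise nor cyclise.

Step 5
Reactants: 9 8,5'-diallyl-3-O-methylquercetin 5,7,3',4'-tetraacetate; 10 2-methylbut-2-ene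
Product: 11 8,5'-diprenyl-3-O-methylquercetin 5,7,3',4'-tetraacetate
Conditions: Grubbs II (10 mol %), 2-methylbut-2-ene (large excess), 1,4-benzoquinone (10 mol %), CH2Cl2, 40 °C, sealed tube
Reagents that add atoms: 2-methylbut-2-ene, CC=C(C)C
Why: The ruthenium alkylidene engages each monosubstituted allyl olefin by [2+2] cycloaddition and cycloreversion (Chauvin cycle), and turnover with 2-methylbut-2-ene delivers an isopropylidene unit to the side-chain CH= carbon while propene leaves, so both C2''=C3'' bonds form in one flask. The closest known reaction type is the Ru-catalysed cross-metathesis of ortho-allylphenol esters with 2-methylbut-2-ene to prenylarenes, here run twice on one molecule. No ring is closed and no stereocentre or E/Z element arises, because each new olefin bears two identical methyl groups. Cross- over homo-metathesis is needed and should be secured by the large excess of the volatile partner; any homodimer or crotyl intermediate is still a reactive disubstituted olefin and is funnelled on, whereas the trisubstituted prenyl product is inert to the catalyst. The allyl double bonds must also stay out of conjugation, which the mild temperature, benzoquinone as hydride scavenger and the acetate masking of all phenols (no free catechol to bind ruthenium) should ensure. The tetrasubstituted, carbonyl-conjugated C2=C3 bond of ring C is too hindered and electron-poor to take part.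

Step 6
Reactants: 11 8,5'-diprenyl-3-O-methylquercetin 5,7,3',4'-tetraacetate
Product: 12 5,7,3',4'-tetrahydroxy-3-methoxy-8,5'-diprenylflavone
Conditions: K2CO3 (2 equiv), MeOH, 0 °C → rt, Ar; then aq. NH4Cl
Reagents that add atoms: none
Why: Base-mediated transesterification (methanolysis) of the four aryl acetates should proceed under conditions that leave the 3-methyl ether and the prenyl olefins alone, and the absence of acid avoids chroman formation from the ortho-prenylphenols.

Compound list
1 | rutin (quercetin 3-O-[α-L-rhamnopyranosyl-(1→6)-β-D-glucopyranoside]) | C[C@@H]1O[C@@H](OC[C@H]2O[C@@H](Oc3c(-c4ccc(O)c(O)c4)oc4cc(O)cc(O)c4c3=O)[C@H](O)[C@@H](O)[C@@H]2O)[C@H](O)[C@H](O)[C@H]1O | starting material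
2 | allyl bromide | C=CCBr | starting material
3 | 7,4'-di-O-allylrutin | C[C@@H]1O[C@@H](OC[C@H]2O[C@@H](Oc3c(-c4ccc(OCC=C)c(O)c4)oc4cc(OCC=C)cc(O)c4c3=O)[C@H](O)[C@@H](O)[C@@H]2O)[C@H](O)[C@H](O)[C@H]1O | intermediate
4 | 7,4'-di-O-allylquercetin | O=c1c(O)c(-c2ccc(OCC=C)c(O)c2)oc2cc(OCC=C)cc(O)c12 | intermediate
5 | iodomethane | CI | starting material
6 | 7,4'-di-O-allyl-3-O-methylquercetin | COc1c(-c2ccc(OCC=C)c(O)c2)oc2cc(OCC=C)cc(O)c2c1=O | intermediate
7 | 5,3'-di-O-acetyl-7,4'-di-O-allyl-3-O-methylquercetin | COc1c(-c2ccc(OCC=C)c(OC(C)=O)c2)oc2cc(OCC=C)cc(OC(C)=O)c2c1=O | intermediate (not isolated)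
8 | 5,3'-di-O-acetyl-8,5'-diallyl-3-O-methylquercetin | COc1c(-c2cc(OC(C)=O)c(O)c(CC=C)c2)oc2c(CC=C)c(O)cc(OC(C)=O)c2c1=O | intermediate (not isolated)
9 | 8,5'-diallyl-3-O-methylquercetin 5,7,3',4'-tetraacetate | COc1c(-c2cc(OC(C)=O)c(OC(C)=O)c(CC=C)c2)oc2c(CC=C)c(OC(C)=O)cc(OC(C)=O)c2c1=O | intermediate
10 | 2-methylbut-2-ene | CC=C(C)C | starting material
11 | 8,5'-diprenyl-3-O-methylquercetin 5,7,3',4'-tetraacetate | COc1c(-c2cc(OC(C)=O)c(OC(C)=O)c(CC=C(C)C)c2)oc2c(CC=C(C)C)c(OC(C)=O)cc(OC(C)=O)c2c1=O | intermediate
12 | 5,7,3',4'-tetrahydroxy-3-methoxy-8,5'-diprenylflavone | COc1c(-c2cc(O)c(O)c(CC=C(C)C)c2)oc2c(CC=C(C)C)c(O)cc(O)c2c1=O | target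

Total step count: 6
Longest linear sequence: 6 steps (rutin 1 to target 12)

Steps most likely to fail

Step 5 (twofold cross-metathesis). The exchange may stall after one side chain. A ruthenium hydride formed from catalyst decay may move an allyl double bond into conjugation with its ring, after which metathesis would shorten that chain. Two flavones may also be linked by homo-metathesis if the partner olefin is lost from the vessel. The fallback builds the olefins by carbonyl olefination instead. It sets out from 9, whose terminal olefins are cleaved (OsO4 cat., NaIO4, 2,6-lutidine, dioxane/H2O, rt) to the dialdehyde 8,5'-bis(2-oxoethyl)-3-O-methylquercetin 5,7,3',4'-tetraacetate F1. A Wittig reaction with isopropylidenetriphenylphosphorane (isopropyltriphenylphosphonium iodide, KHMDS, THF, −78 °C) then installs both CMe2 termini. Any acetate stripped by the ylide is restored with Ac2O/pyridine, and the material rejoins the route at 11.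

Step 4 (acetylative double Claisen rearrangement). Acetyl transfer between phenols in the hot amine may uncap O5 before the ring-A shift, so that part of the allyl group travels to C6 instead of C8. Long heating may also close ortho-allylphenols that escaped acetylation to dihydrobenzofurans. A C6 isomer, if formed, would have to be removed by chromatography at 9. The fallback moves regiocontrol from an ester made in the flask to an isolated, thermally inert acetal ether and separates rearrangement, unmasking and acetylation. It sets out from 6, which is capped (MOMCl, NaH, DMF, 0 °C → rt) as 7,4'-di-O-allyl-5,3'-bis-O-(methoxymethyl)-3-O-methylquercetin F2. Heating (PhNEt2, 200 °C, Ar) should give 8,5'-diallyl-5,3'-bis-O-(methoxymethyl)-3-O-methylquercetin F3. Mild acid (HCl, MeOH, 40 °C), applied before any prenyl group is present, frees 8,5'-diallyl-3-O-methylquercetin F4. Peracetylation (Ac2O, pyridine, DMAP) brings the material back at 9.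

Step 3 (3-O-methylation). Once O3 is consumed, further methyl transfer to O3' (and slowly to O5) may set in, or the reaction may have to be stopped short of full conversion to avoid it. The fallback methylates O3 at a stage where the catechol is tied up and allylates O4' last. It sets out from rutin 1, which is hydrolysed (aq. HCl, EtOH, reflux) to quercetin F5. The catechol is bridged (Ph2CCl2, Ph2O, 175 °C) as 3',4'-O-diphenylmethylenequercetin F6. The most acidic remaining phenol is allylated (allyl bromide 1.1 equiv, K2CO3, DMF) to 7-O-allyl-3',4'-O-diphenylmethylenequercetin F7. The only non-chelated hydroxyl left is methylated (MeI, K2CO3, DMF) to 7-O-allyl-3-O-methyl-3',4'-O-diphenylmethylenequercetin F8. The ketal is removed (AcOH/H2O 4:1, reflux) to give 7-O-allyl-3-O-methylquercetin F9. A single allylation at the more acidic 4'-OH (allyl bromide 1.0 equiv, K2CO3, DMF, 0 °C) returns the material at 6.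

Further compounds
F1 | step 5 | 8,5'-bis(2-oxoethyl)-3-O-methylquercetin 5,7,3',4'-tetraacetate | COc1c(-c2cc(OC(C)=O)c(OC(C)=O)c(CC=O)c2)oc2c(CC=O)c(OC(C)=O)cc(OC(C)=O)c2c1=O
F2 | step 4 | 7,4'-di-O-allyl-5,3'-bis-O-(methoxymethyl)-3-O-methylquercetin | COc1c(-c2ccc(OCC=C)c(OCOC)c2)oc2cc(OCC=C)cc(OCOC)c2c1=O
F3 | step 4 | 8,5'-diallyl-5,3'-bis-O-(methoxymethyl)-3-O-methylquercetin | COc1c(-c2cc(OCOC)c(O)c(CC=C)c2)oc2c(CC=C)c(O)cc(OCOC)c2c1=O
F4 | step 4 | 8,5'-diallyl-3-O-methylquercetin | COc1c(-c2cc(O)c(O)c(CC=C)c2)oc2c(CC=C)c(O)cc(O)c2c1=O
F5 | step 3 | quercetin | O=c1c(O)c(-c2ccc(O)c(O)c2)oc2cc(O)cc(O)c12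
F6 | step 3 | 3',4'-O-diphenylmethylenequercetin | O=c1c(O)c(-c2ccc3OC(c4ccccc4)(c4ccccc4)Oc3c2)oc2cc(O)cc(O)c12
F7 | step 3 | 7-O-allyl-3',4'-O-diphenylmethylenequercetin | O=c1c(O)c(-c2ccc3OC(c4ccccc4)(c4ccccc4)Oc3c2)oc2cc(OCC=C)cc(O)c12
F8 | step 3 | 7-O-allyl-3-O-methyl-3',4'-O-diphenylmethylenequercetin | COc1c(-c2ccc3OC(c4ccccc4)(c4ccccc4)Oc3c2)oc2cc(OCC=C)cc(O)c2c1=O
F9 | step 3 | 7-O-allyl-3-O-methylquercetin | COc1c(-c2ccc(O)c(O)c2)oc2cc(OCC=C)cc(O)c2c1=O
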